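**The neighbour.** Violet is a neighbour of this flask: it has the same incoming ligand, 1.36 M, but 0.46 M of starting complex against 0.91 M.

| setting | ochre | grey | violet | flask |
|---|---|---|---|---|
| starting complex | 0.91 M | 0.91 M | 0.46 M | 0.91 M |
| incoming ligand | 0.68 M | 1 M | 1.36 M | 1.36 M |
| remark | run made earlier | run made earlier | run made earlier |  |
| time |  |  |  | 20 h |

| run | time / h | complex with one exchanged / % | starting complex / % |
|---|---|---|---|
| ochre | 3.00 | 0 | 99 |
| ochre | 6.00 | 3 | 99 |
| ochre | 10.0 | 2 | 96 |
| ochre | 12.0 | 6 | 95 |
| ochre | 15.0 | 8 | 92 |
| grey | 1.33 | 0 | 99 |
| grey | 2.50 | 1 | 100 |
| grey | 5.00 | 5 | 96 |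
| grey | 8.00 | 6 | 93 |
| grey | 15.0 | 12 | 87 |
| violet | 3.00 | 5 | 95 |
| violet | 6.00 | 5 | 94 |
| violet | 10.0 | 10 | 90 |
| violet | 12.0 | 12 | 88 |
| violet | 15.0 | 12 | 87 |

(scatter of a reading: 1.5 percentage points)

- what is said of complex with one exchanged includes crystals
- crystals is a solid; its amount is given per volume of the solution
- reactions considered so far: starting complex + incoming ligand <-> leaving ligand + complex with one exchanged; complex with one exchanged + incoming ligand <-> leaving ligand + complex with two exchanged; crystals <-> complex with one exchanged

1. amount of complex with one exchanged in percent of the starting complex charged, at 2.0 h, 6.0 h, 12 h and 20 h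

In every run the starting complex and the complex with one exchanged sum to about the whole charge, so I treat first exchange as the step at work. I take it as first order in each partner. While c(incoming ligand) holds nearly steady, the starting complex then decays pseudo-first-order, and its percent course depends on the ligand level, not on its own charge. Violet should therefore give the flask's opening pace.

**Ligand drain.** Each complex exchanged costs one incoming ligand. Dividing the ligand's fractional rate of loss by the complex's, time drops out, which leaves the ligand drain, c(starting complex)/c(incoming ligand) as charged: 0.669 in the flask, and 0.338 in violet. It is the fraction of the ligand lost per fraction of complex converted, and it is larger in the flask than in violet.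

**My reckoning.** Violet's 87% of starting complex at 15.0 h reads as a decay constant of 0.00928 h⁻¹, and that reading carries the scatter. Carried to 20 h, this gives 16.9% converted. By my reckoning the flask has then lost 11.3% of its ligand, and violet 4.39% of its own at its reading. Halving the difference for the average over each run, I put the flask on average at 3.47% less ligand than violet. I commit to 16.4% of complex with one exchanged at 20 h.

The forecast gives 2%, 6%, 12% and 18%, “slowing as ligand and complex are consumed”, and its last value stands above mine.

**The flask.** It gives 1.99%, 5.68%, 10.6% and 16.5%.

    starting complex + incoming ligand ⇌ leaving ligand + complex with one exchanged (K = 15.0, k = 0.00750 L mol⁻¹ h⁻¹)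
    complex with one exchanged + incoming ligand ⇌ leaving ligand + complex with two exchanged (K = 1.60, k = 0.00620 L mol⁻¹ h⁻¹)
    crystals ⇌ complex with one exchanged, rate k3*(cs3 - [complex with one exchanged]) while solid is left; crystals form when [complex with one exchanged] > cs3 (solubility = 0.0540 M, k = 0.800 h⁻¹)

The forward half-life of dissolved complex with one exchanged by the second exchange, with the other concentrations as charged, is 82 h, long against the 20 h, and complex with two exchanged stands at 0.876% at 20.0 h. The flask has converted 17.4% of its starting complex, and with one incoming ligand counted for each first exchange and one for each second, the drain puts the incoming ligand left at 87.8% of its charge. The flask holds 88%.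

(The earlier runs and the new flask were computed for an exercise, and the scatter is random.)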